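**Plan**
- Retrosynthetic cuts, in order: the two MOM caps on the benzophenone ring; the two C–CH3 bonds at the quaternary carbon of the cyclohexadienone (filicinic) ring; the bond from the bridging CH2 to the phloroglucinol ring; then, on the benzophenone ring, the second MOM cap, the O–prenyl bond, the ring–CHO bond and the first MOM cap.
- Enabling feature: the C(CH3)2 carbon of the filicinic ring lies between the enol carbon C–OH and the ring C=O. It is therefore the single unsubstituted carbon, flanked by two oxygen-bearing carbons, of an aromatic 3-benzyl-acylphloroglucinol, and two C-methylations there convert the arene into the enolised trione.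
- Forward: no ring is formed. The benzophenone ring comes from 2,4,6-trihydroxybenzophenone (MOM on the 4-OH, ortho-formylation, prenylation of the OH para to CHO, second MOM, reduction) and the other ring from phloroisobutyrophenone. The two are joined at the bridging CH2 by Friedel–Crafts benzylation.
- gem-Dimethylation then dearomatises the acylphloroglucinol ring, and mild acid removes both MOM groups.
- Stereochemistry: the target has no stereocentre and no stereogenic double bond, so nothing has to be set or protected against scrambling.

Key step: step 7

Remark on the chemistry: the target is achiral and is drawn as one enol tautomer of the trione ring; the tautomers interconvert freely. 2,4,6-Trihydroxybenzophenone and phloroisobutyrophenone are assumed to be purchasable.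

**Route**

Step 1
Reactants: 1 2,4,6-trihydroxybenzophenone; 2 chloromethyl methyl ether
Product: 3 2,6-dihydroxy-4-(methoxymethoxy)benzophenone
Conditions: MOMCl (1.05 equiv), i-Pr2NEt (1.2 equiv), THF, 0 °C → rt
Reagents that add atoms: chloromethyl methyl ether 2, COCCl
Why: Williamson-type MOM ether formation should occur at the 4-OH, the only hydroxyl not hydrogen-bonded to the benzoyl carbonyl and the most acidic one (para to C=O), before either chelated ortho hydroxyl reacts with the single equivalent of MOMCl.

Step 2
Reactants: 3 2,6-dihydroxy-4-(methoxymethoxy)benzophenone; 4 paraformaldehyde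
Product: 6 3-benzoyl-2,4-dihydroxy-6-(methoxymethoxy)benzaldehyde, via hydroxymethyl phenol 5 (not isolated)
Conditions: MgCl2 (2.5 equiv), Et3N (5 equiv), (CH2O)n (2.5 equiv), MeCN, 70 °C; cold aq. citric acid work-up
Reagents that add atoms: paraformaldehyde 4 (as formaldehyde), C=O
Why: In this magnesium-mediated ortho-formylation of a phenol (Casnati–Skattebøl reaction) the magnesium phenoxide delivers formaldehyde to the carbon next to a phenolic oxygen and a second formaldehyde oxidises the benzylic alkoxide by hydride transfer; the two free ring carbons are equivalent by symmetry, the non-acidic medium spares the MOM ether, and the first formyl group deactivates the ring towards a second formylation.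

Step 3
Reactants: 6 3-benzoyl-2,4-dihydroxy-6-(methoxymethoxy)benzaldehyde; 7 prenyl bromide (1-bromo-3-methylbut-2-ene)
Product: 8 3-benzoyl-2-hydroxy-6-(methoxymethoxy)-4-[(3-methylbut-2-en-1-yl)oxy]benzaldehyde
Conditions: prenyl bromide (1.1 equiv), K2CO3 (1.2 equiv), acetone, rt → 40 °C
Reagents that add atoms: prenyl bromide 7, CC(C)=CCBr
Why: Williamson ether synthesis should select the 4-OH, which is para to the formyl group and flanked by only one acyl substituent and so is the more acidic and accessible phenol, whereas the 2-OH is held between the formyl and benzoyl groups in a strong resonance-assisted hydrogen bond.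

Step 4
Reactants: 8 3-benzoyl-2-hydroxy-6-(methoxymethoxy)-4-[(3-methylbut-2-en-1-yl)oxy]benzaldehyde; 2 chloromethyl methyl ether
Product: 9 3-benzoyl-2,6-bis(methoxymethoxy)-4-[(3-methylbut-2-en-1-yl)oxy]benzaldehyde
Conditions: NaH (1.3 equiv), MOMCl (1.5 equiv), THF/DMF, 0 °C → rt
Reagents that add atoms: chloromethyl methyl ether 2, COCCl
Why: MOM ether formation through the sodium phenoxide should succeed because irreversible deprotonation breaks the chelate of the last hydroxyl, while the non-enolisable aldehyde, the diaryl ketone, the prenyl ether and the first MOM ether are inert to NaH and MOMCl.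

Step 5
Reactants: 9 3-benzoyl-2,6-bis(methoxymethoxy)-4-[(3-methylbut-2-en-1-yl)oxy]benzaldehyde
Product: 10 [3-(hydroxymethyl)-2,4-bis(methoxymethoxy)-6-[(3-methylbut-2-en-1-yl)oxy]phenyl](phenyl)methanone
Conditions: NaBH4 (0.5 equiv), THF/MeOH, −20 °C → 0 °C; aq. NH4Cl
Reagents that add atoms: none
Why: Chemoselective borohydride reduction should stop at the benzylic alcohol because the aldehyde reacts far faster than the diaryl ketone, which is twisted between two ortho substituents and deactivated by ortho and para oxygen donors.

Step 6
Reactants: 10 [3-(hydroxymethyl)-2,4-bis(methoxymethoxy)-6-[(3-methylbut-2-en-1-yl)oxy]phenyl](phenyl)methanone; 11 phloroisobutyrophenone (2-methyl-1-(2,4,6-trihydroxyphenyl)propan-1-one)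
Product: 12 1-{3-[3-benzoyl-2,6-bis(methoxymethoxy)-4-(prenyloxy)benzyl]-2,4,6-trihydroxyphenyl}-2-methylpropan-1-one
Conditions: 11 (3 equiv), HFIP/CH2Cl2, rt, slow addition of 10; excess 11 recovered
Reagents that add atoms: none
Why: In this dehydrative Friedel–Crafts benzylation HFIP should ionise the 2,4,6-trioxygenated benzylic alcohol to a strongly stabilised benzylic cation that is captured by one of the two equivalent free ring carbons of the electron-rich phloroglucinol, the excess nucleophile suppressing a second benzylation and the absence of a strong acid sparing the MOM and prenyl ethers.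

Step 7
Reactants: 12 1-{3-[3-benzoyl-2,6-bis(methoxymethoxy)-4-(prenyloxy)benzyl]-2,4,6-trihydroxyphenyl}-2-methylpropan-1-one; 13 iodomethane
Product: 15 sarothralin bis(methoxymethyl) ether (4-[3-benzoyl-2,6-bis(methoxymethoxy)-4-(prenyloxy)benzyl]-3,5-dihydroxy-6,6-dimethyl-2-(2-methylpropanoyl)cyclohexa-2,4-dien-1-one), via mono-C-methyl phenol 14 (not isolated)
Conditions: NaOMe (4 equiv), MeI (2.1 equiv), MeOH, 0 °C → rt; aq. NaH2PO4 (pH ca. 5)
Reagents that add atoms: iodomethane 13, CI
Why: Methoxide turns the three phenols of the acylphloroglucinol ring into a polyphenoxide whose only unsubstituted ring carbon, lying between two oxygen-bearing carbons, attacks iodomethane by SN2 to give the mono-C-methyl phenol 14 after tautomerisation. 14 is ionised again and the same carbon, now bearing a methyl group, attacks a second iodomethane to give the cross-conjugated enolised trione, which has no ring hydrogen left with which to rearomatise. The closest known reaction is the base-mediated dearomative C-methylation of acylphloroglucinols to acylfilicinic acids. No ring is closed and no stereocentre arises, because the new quaternary carbon carries two identical methyl groups. The step needs carbon rather than oxygen alkylation, reaction in one ring only and a stop after two methyl groups: the protic solvent solvates the phenoxide oxygens and directs the soft electrophile to carbon, the two MOM ethers leave the benzophenone ring without an ionisable hydroxyl, and the filicinic acid anion formed after the second methylation is a delocalised vinylogous carboxylate that should react only slowly with the limited iodomethane. Quaternisation of the bridge-bearing carbon is disfavoured by the bulky di-ortho-substituted aryl group on the methylene, and the MOM caps also prevent base-induced scission of the bridge, since no quinone methide can form on the benzophenone ring.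

Step 8
Reactants: 15 sarothralin bis(methoxymethyl) ether
Product: 17 sarothralin, via para-MOM monoether 16 (not isolated)
Conditions: HCl (ca. 0.5 M) in MeOH/THF, 0 °C → rt, monitored; pH 5 phosphate buffer
Reagents that add atoms: none
Why: Acid-catalysed acetal methanolysis should free both phenols because ionisation of an aryl MOM ether to the methoxymethyl oxocarbenium ion is far faster than ionisation of the aryl prenyl ether to a prenyl cation, the MOM next to the benzoyl group leaving first with chelation assistance, while the diarylmethane and the enolised trione tolerate dilute acid.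

**Compound list**

1 | 2,4,6-trihydroxybenzophenone | O=C(c1ccccc1)c1c(O)cc(O)cc1O | starting material
2 | chloromethyl methyl ether (MOMCl) | COCCl | starting material
3 | 2,6-dihydroxy-4-(methoxymethoxy)benzophenone | COCOc1cc(O)c(C(=O)c2ccccc2)c(O)c1 | intermediate
4 | paraformaldehyde (source of formaldehyde) | C=O | starting material
5 | 2,6-dihydroxy-3-(hydroxymethyl)-4-(methoxymethoxy)benzophenone (formed in the flask as its magnesium salt) | COCOc1cc(O)c(C(=O)c2ccccc2)c(O)c1CO | intermediate
6 | 3-benzoyl-2,4-dihydroxy-6-(methoxymethoxy)benzaldehyde | COCOc1cc(O)c(C(=O)c2ccccc2)c(O)c1C=O | intermediate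
7 | prenyl bromide (1-bromo-3-methylbut-2-ene) | CC(C)=CCBr | starting material
8 | 3-benzoyl-2-hydroxy-6-(methoxymethoxy)-4-[(3-methylbut-2-en-1-yl)oxy]benzaldehyde | COCOc1cc(OCC=C(C)C)c(C(=O)c2ccccc2)c(O)c1C=O | intermediate
9 | 3-benzoyl-2,6-bis(methoxymethoxy)-4-[(3-methylbut-2-en-1-yl)oxy]benzaldehyde | COCOc1cc(OCC=C(C)C)c(C(=O)c2ccccc2)c(OCOC)c1C=O | intermediate
10 | [3-(hydroxymethyl)-2,4-bis(methoxymethoxy)-6-[(3-methylbut-2-en-1-yl)oxy]phenyl](phenyl)methanone | COCOc1cc(OCC=C(C)C)c(C(=O)c2ccccc2)c(OCOC)c1CO | intermediate
11 | phloroisobutyrophenone (2-methyl-1-(2,4,6-trihydroxyphenyl)propan-1-one) | CC(C)C(=O)c1c(O)cc(O)cc1O | starting material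
12 | 1-{3-[3-benzoyl-2,6-bis(methoxymethoxy)-4-(prenyloxy)benzyl]-2,4,6-trihydroxyphenyl}-2-methylpropan-1-one | CC(C)=CCOc1cc(OCOC)c(Cc2c(O)cc(O)c(C(=O)C(C)C)c2O)c(OCOC)c1C(=O)c1ccccc1 | intermediate
13 | iodomethane | CI | starting material
14 | 1-{3-[3-benzoyl-2,6-bis(methoxymethoxy)-4-(prenyloxy)benzyl]-2,4,6-trihydroxy-5-methylphenyl}-2-methylpropan-1-one (formed in the flask) | CC(C)=CCOc1cc(OCOC)c(Cc2c(O)c(C)c(O)c(C(=O)C(C)C)c2O)c(OCOC)c1C(=O)c1ccccc1 | intermediate
15 | sarothralin bis(methoxymethyl) ether | CC(C)=CCOc1cc(OCOC)c(CC2=C(O)C(C)(C)C(=O)C(C(=O)C(C)C)=C2O)c(OCOC)c1C(=O)c1ccccc1 | intermediate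
16 | sarothralin mono(methoxymethyl) ether, MOM on the oxygen para to the benzoyl group (formed in the flask) | CC(C)=CCOc1cc(OCOC)c(CC2=C(O)C(C)(C)C(=O)C(C(=O)C(C)C)=C2O)c(O)c1C(=O)c1ccccc1 | intermediate
17 | sarothralin | CC(C)=CCOc1cc(O)c(CC2=C(O)C(C)(C)C(=O)C(C(=O)C(C)C)=C2O)c(O)c1C(=O)c1ccccc1 | target

**Count**
Total steps: 8. Longest linear sequence: 8 steps (1 → 17); phloroisobutyrophenone 11 enters convergently in step 6.

**Steps most likely to fail**

Step 7. Methylation may run past two methyl groups, or go to the bridge-bearing carbon or to oxygen, giving mixtures that are hard to separate. The fallback sets the gem-dimethyl group before the bridge is made. It sets out from 11, which with NaOMe and iodomethane 13 in MeOH should pass through 3-methylphloroisobutyrophenone F1 to isobutyrylfilicinic acid F2, a known type of dearomative methylation whose product is separated from its aromatic dimethyl isomer. F2 has a single nucleophilic ring carbon and would be benzylated with alcohol 10 in HFIP as in step 6, which returns to the route at 15.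

Step 6. The benzylic cation may be captured by the neighbouring MOM oxygen (cyclisation with loss of the cap), or the product may be benzylated a second time, in competition with the intended C–C bond formation. The fallback avoids ionising conditions. It sets out from 10, which with MsCl and Et3N in CH2Cl2 at −20 °C should give the benzylic chloride F3, used crude. F3 would then C-alkylate the monosodium salt of 11 (NaH, toluene/THF, 0 °C, excess 11), a tight-ion-pair phenoxide C-benzylation, and the route is rejoined at 12.

Step 8. The prenyl ether may be lost by acid ionisation, or migrate to carbon, before the slower para-MOM group has gone. The fallback replaces solvolysis by a protecting-group exchange under base-buffered, aprotic conditions. It sets out from 15, which with excess TESOTf and 2,2′-bipyridyl in CH2Cl2 at 0 °C should exchange both aryl MOM ethers for silyl ethers and silylate the two enols, giving the tetrakis(triethylsilyl) ether F4. Without purification F4 would be desilylated with TBAF buffered by acetic acid in THF at 0 °C, which returns to the route at 17.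

**Further compounds**
F1 | step 7 | 2-methyl-1-(2,4,6-trihydroxy-3-methylphenyl)propan-1-one (3-methylphloroisobutyrophenone) | CC(C)C(=O)c1c(O)cc(O)c(C)c1O
F2 | step 7 | isobutyrylfilicinic acid (3,5-dihydroxy-6,6-dimethyl-2-(2-methylpropanoyl)cyclohexa-2,4-dien-1-one) | CC(C)C(=O)C1=C(O)C=C(O)C(C)(C)C1=O
F3 | step 6 | [3-(chloromethyl)-2,4-bis(methoxymethoxy)-6-[(3-methylbut-2-en-1-yl)oxy]phenyl](phenyl)methanone | COCOc1cc(OCC=C(C)C)c(C(=O)c2ccccc2)c(OCOC)c1CCl
F4 | step 8 | sarothralin tetrakis(triethylsilyl) ether (both benzophenone-ring phenols and both enols silylated) | CC(C)=CCOc1cc(O[Si](CC)(CC)CC)c(CC2=C(O[Si](CC)(CC)CC)C(C)(C)C(=O)C(C(=O)C(C)C)=C2O[Si](CC)(CC)CC)c(O[Si](CC)(CC)CC)c1C(=O)c1ccccc1
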